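Locants (labdane type): cyclohexane = C5–C6–C7–C8–C9–C10. C5 bears CMe2CO2H (C4, C3), C10 bears CH3 and CH2CO2H (C1, C2), C8 bears CH3 (C17) and O. Tetrahydropyran = O–C8–C9–C11–C12–C13; oxirane = C14–C15.
Late stage: the acids come from benzyl esters and the terminal oxirane from a 14,15-diol. The tetrahydropyran comes from 6-exo opening (inversion at C13) of a nerol-derived Sharpless 13,14-epoxide by the C8 tertiary alcohol. That alcohol comes from a C8 ketone (methylenation, hydration), and CH2CO2H comes from an allyl group.
Key disconnection: the cyclohexanone C5–C10 comes from a cyclopentanone built of C5, C6, C7, C8 and C10, which carries C9 on C10 as an exocyclic radical precursor. A radical 1,2-acyl shift (C8 moves from C10 to C9) enlarges the ring by C9, and the tertiary C10 radical is allylated in the same operation.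
Enabling feature: the O-bearing fusion carbon C8 lies 1,3 to the quaternary C10 across the fusion CH C9. With C8 at the ketone level, C8(=O)/C10/C9• is a β-keto-radical triad. C10 is flanked on one ring face by the C5 arm and the C9 chain, which sends the new C10–C1 bond to the other face.
The cyclopentanone comes from 2-methylcyclopent-2-enone, an isobutyrate silyl ketene acetal (asymmetric Mukaiyama–Michael addition, sets C5) and an epoxy aldehyde (aldol). Ring order: 13,14-oxirane (temporary), cyclopentane (bought) → cyclohexane, tetrahydropyran, 14,15-oxirane.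

Key step: step 8

Remark: the facial sense of the catalyst in step 5 is assigned by analogy only. The catalyst antipode that gives (S)-8 is meant; if the sense is opposite, the other antipode is used.

Step 1
Reactants: 1 nerol
Product: 2 (2R,3S)-2,3-epoxynerol
Conditions: Ti(Oi-Pr)4 (cat.), D-(−)-diethyl tartrate (cat.), t-BuOOH, 4 Å MS, CH2Cl2, −20 °C
Reagents that add atoms: tert-butyl hydroperoxide, CC(C)(C)OO
Why: Katsuki–Sharpless asymmetric epoxidation; the D-tartrate complex delivers oxygen to the face of the (Z)-allylic alcohol that gives the (2R,3S)-epoxide (future C14 and C13), and the remote alkene is left alone because only the allylic alcohol binds to titanium.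

Step 2
Reactants: 2 (2R,3S)-2,3-epoxynerol
Product: 3 TBS ether of 2
Conditions: TBSCl, imidazole, CH2Cl2, 0 °C to rt
Reagents that add atoms: tert-butyldimethylsilyl chloride, CC(C)(C)[Si](C)(C)Cl
Why: Standard O-silylation of a primary alcohol; no stereocentre is touched.

Step 3
Reactants: 3 TBS ether of 2
Product: 4 epoxy aldehyde
Conditions: O3, CH2Cl2, −78 °C; Me2S, −78 °C to rt
Reagents that add atoms: ozone, [O-][O+]=O
Why: Ozonolysis with reductive work-up cleaves the only C=C bond; epoxide and silyl ether are inert, and the aldehyde carbon is the future C9.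

Step 4
Reactants: 5 benzyl isobutyrate
Product: 6 silyl ketene acetal of benzyl isobutyrate
Conditions: LDA, THF, −78 °C; TMSCl, −78 °C to rt
Reagents that add atoms: chlorotrimethylsilane, C[Si](C)(C)Cl
Why: Ester enolisation and O-silylation (silyl ketene acetal formation); there is no geometry issue because the enolate carbon bears two methyl groups.

Step 5
Reactants: 7 2-methylcyclopent-2-en-1-one, 6 silyl ketene acetal of benzyl isobutyrate
Product: 8 (S)-configured enol silane
Conditions: chiral oxazaborolidinium triflimide (cat.), Ph3PO (cat.), toluene, −20 °C; non-aqueous work-up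
Reagents that add atoms: none
Why: Catalytic asymmetric Mukaiyama–Michael addition; the chiral Lewis acid binds the enone carbonyl and shields one face of the β-carbon, which sets C5, and silyl transfer leaves the regiodefined C8=C10 enol silane.

Step 6
Reactants: 8 (S)-configured enol silane, 4 epoxy aldehyde
Product: 10 aldol, via potassium enolate 9 (not isolated)
Conditions: KOt-Bu, THF, −78 to −40 °C; 4, −78 °C; AcOH in THF, −78 °C
Reagents that add atoms: potassium tert-butoxide, CC(C)(C)[O-].[K+] (its potassium stands only in 9)
Why: Alkoxide desilylation frees the regiodefined tetrasubstituted enolate, and aldol addition occurs on the ring face opposite the bulky C5 arm; the configurations at C10 and C9 need no control because both become radical centres in step 8, and the cold acid quench forestalls retro-aldol cleavage.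

Step 7
Reactants: 10 aldol
Product: 11 O-phenyl thionocarbonate
Conditions: PhOC(S)Cl, pyridine, DMAP (cat.), CH2Cl2, 0 °C to rt
Reagents that add atoms: O-phenyl chlorothionoformate, ClC(=S)Oc1ccccc1
Why: O-Thioacylation as used for Barton–McCombie activation; the weakly basic medium avoids retro-aldol cleavage, and β-elimination is impossible because C10 bears no hydrogen.

Step 8
Reactants: 11 O-phenyl thionocarbonate
Product: 12 ring-enlarged allyl ketone
Conditions: allylSnBu3 (3 equiv, about 0.1 M), AIBN (portions), benzene, 80 °C
Reagents that add atoms: allyltributylstannane, C=CC[Sn](CCCC)(CCCC)CCCC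
Why: Proposed new method: Bu3Sn• adds to the C=S group and releases the secondary C9 radical, which attacks the neighbouring C8 carbonyl carbon to give a bicyclo[3.1.0]hexan-1-oxyl radical; β-scission of the fusion bond C8–C10 (net 1,2-acyl shift) inserts C9 into the ring, turns the cyclopentanone into the cyclohexanone and leaves the tertiary C10 radical, which is allylated by SH2′ attack on the stannane with release of chain-carrying Bu3Sn•. The closest known reaction types are the Dowd–Beckwith ring expansion of 2-(halomethyl)cycloalkanones and the Keck radical allylation; new here are their merger on a substrate without a radical-stabilising ester and the intermolecular construction of a quaternary centre by the ring-expanded radical. The only ring closure is the transient, reversible 3-exo-trig closure onto C=O; the six-membered ring arises by one-carbon enlargement of the five-membered ring, driven by the change from a secondary to a tertiary radical and by relief of cyclopentanone strain. At C9 the chain takes the exo position of the cyclopropyloxy radical and so ends equatorial and cis to the C5 arm (this centre is α to the ketone and can also be corrected by base); at C10 the planar radical has the C5 arm and the C9 chain on the same ring face, so the stannane attacks the opposite face (1,2-anti induction from both sides), which places allyl trans to both and the methyl group axial as in the target. The step needs the unimolecular shift to outrun direct allylation at C9 and the congested C10 radical to survive until trapped; this is secured by the absence of any hydrogen donor, the moderate stannane concentration, and the masking of the side-chain alkene as the epoxide, so that no 5-exo or 6-endo cyclisation competes.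

Step 9
Reactants: 12 ring-enlarged allyl ketone
Product: 13 keto aldehyde
Conditions: O3, CH2Cl2, −78 °C; Me2S, −78 °C to rt
Reagents that add atoms: ozone, [O-][O+]=O
Why: Ozonolysis of the only alkene with reductive work-up; the product is used at once to avoid intramolecular aldol reactions.

Step 10
Reactants: 13 keto aldehyde
Product: 14 keto acid
Conditions: NaClO2, NaH2PO4, 2-methyl-2-butene, t-BuOH/H2O, 0 °C to rt
Reagents that add atoms: sodium chlorite, [O-]Cl=O.[Na+]
Why: Pinnick oxidation; the buffered medium spares the epoxide, silyl ether, ketone and benzyl ester.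

Step 11
Reactants: 14 keto acid
Product: 15 keto dibenzyl ester
Conditions: BnBr, K2CO3, DMF, rt
Reagents that add atoms: benzyl bromide, BrCc1ccccc1
Why: SN2 O-alkylation of the carboxylate; the mild base can only equilibrate C9 towards the desired equatorial epimer.

Step 12
Reactants: 15 keto dibenzyl ester
Product: 16 C8 exocyclic methylene compound
Conditions: Ph3PCH3Br, KOt-Bu, THF, 0 to 40 °C
Reagents that add atoms: methyltriphenylphosphonium bromide, C[P+](c1ccccc1)(c1ccccc1)c1ccccc1.[Br-]
Why: Wittig methylenation of the ketone, which is more electrophilic than the two hindered esters; the new carbon is C17.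

Step 13
Reactants: 16 C8 exocyclic methylene compound
Product: 17 C8 tertiary alcohol
Conditions: Mn(dpm)3 (cat.), PhSiH3, O2 (1 atm), i-PrOH/CH2Cl2, 0 °C; PPh3
Reagents that add atoms: dioxygen, O=O
Why: Mukaiyama hydration (hydrogen-atom transfer to the CH2 terminus, O2 capture of the tertiary C8 radical, reduction of the peroxide); O2 should approach from the equatorial side because the axial side is blocked by the syn-axial C10 methyl group, which gives the equatorial C8–O bond and the axial C8 methyl of the target.

Step 14
Reactants: 17 C8 tertiary alcohol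
Product: 19 pyran diol, via pyran silyl ether 18 (not isolated)
Conditions: CSA (cat.), CH2Cl2, 0 °C; then MeOH, rt
Reagents that add atoms: none
Why: Acid-catalysed intramolecular epoxide opening, 6-exo-tet at the tertiary C13 (favoured over 7-endo on both ring-size and electronic grounds), with inversion at C13 and no change at C14; methanolysis then removes the primary silyl ether.

Step 15
Reactants: 19 pyran diol
Product: 21 dibenzyl ester of the target, via primary tosylate 20 (not isolated)
Conditions: NaH (2.2 equiv), 1-tosylimidazole, THF, 0 °C to rt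
Reagents that add atoms: 1-(p-toluenesulfonyl)imidazole, Cc1ccc(cc1)S(=O)(=O)n1ccnc1 (its tosyl group stands only in 20)
Why: Selective sulfonylation of the primary alkoxide followed by 3-exo-tet Williamson closure by the C14 alkoxide; no bond to C14 is broken, so its configuration is retained.

Step 16
Reactants: 21 dibenzyl ester of the target
Product: 22 target diacid
Conditions: H2 (1 atm), Pd/C, EtOAc, rt
Reagents that add atoms: none
Why: Neutral hydrogenolysis of both benzyl esters; the non-benzylic oxirane and the tertiary ether should not be cleaved, and no acid or base that could open the oxirane is present.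

Compound list
1 | nerol, (2Z)-3,7-dimethylocta-2,6-dien-1-ol | CC(C)=CCC/C(C)=C\CO | starting material
2 | [(2R,3S)-3-methyl-3-(4-methylpent-3-en-1-yl)oxiran-2-yl]methanol | CC(C)=CCC[C@]1(C)O[C@@H]1CO | intermediate
3 | tert-butyldimethylsilyl ether of 2 | CC(C)=CCC[C@]1(C)O[C@@H]1CO[Si](C)(C)C(C)(C)C | intermediate
4 | 3-[(2S,3R)-3-{[(tert-butyldimethylsilyl)oxy]methyl}-2-methyloxiran-2-yl]propanal | O=CCC[C@]1(C)O[C@@H]1CO[Si](C)(C)C(C)(C)C | intermediate
5 | benzyl isobutyrate (benzyl 2-methylpropanoate) | CC(C)C(=O)OCc1ccccc1 | starting material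
6 | {[1-(benzyloxy)-2-methylprop-1-en-1-yl]oxy}trimethylsilane | CC(C)=C(OCc1ccccc1)O[Si](C)(C)C | intermediate
7 | 2-methylcyclopent-2-en-1-one | CC1=CCCC1=O | starting material
8 | benzyl 2-methyl-2-[(1S)-2-methyl-3-(trimethylsilyloxy)cyclopent-2-en-1-yl]propanoate | CC(C)(C(=O)OCc1ccccc1)[C@H]1CCC(O[Si](C)(C)C)=C1C | intermediate
9 | potassium enolate derived from 8 | CC(C)(C(=O)OCc1ccccc1)[C@H]1CCC([O-])=C1C.[K+] | intermediate
10 | benzyl 2-[(1S,2S)-2-{1-hydroxy-3-[(2S,3R)-3-(TBSO-methyl)-2-methyloxiran-2-yl]propyl}-2-methyl-3-oxocyclopentyl]-2-methylpropanoate (hydroxyalkyl group trans to the C5 arm; both C9 carbinol epimers) | CC(C)(C(=O)OCc1ccccc1)[C@H]1CCC(=O)[C@]1(C)C(O)CC[C@]2(C)O[C@@H]2CO[Si](C)(C)C(C)(C)C | intermediate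
11 | O-phenyl thionocarbonate of 10 (at the C9 oxygen) | CC(C)(C(=O)OCc1ccccc1)[C@H]1CCC(=O)[C@]1(C)C(OC(=S)Oc1ccccc1)CC[C@]2(C)O[C@@H]2CO[Si](C)(C)C(C)(C)C | intermediate
12 | benzyl 2-[(1S,2R,3S)-2-allyl-3-{2-[(2S,3R)-3-(TBSO-methyl)-2-methyloxiran-2-yl]ethyl}-2-methyl-4-oxocyclohexyl]-2-methylpropanoate (allyl trans to the C5 arm and to the C9 chain) | CC(C)(C(=O)OCc1ccccc1)[C@H]1CCC(=O)[C@@H](CC[C@]2(C)O[C@@H]2CO[Si](C)(C)C(C)(C)C)[C@]1(C)CC=C | intermediate
13 | keto aldehyde: 12 with CH2CHO in place of allyl, same configuration | CC(C)(C(=O)OCc1ccccc1)[C@H]1CCC(=O)[C@@H](CC[C@]2(C)O[C@@H]2CO[Si](C)(C)C(C)(C)C)[C@]1(C)CC=O | intermediate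
14 | keto acid: 12 with CH2CO2H in place of allyl, same configuration | CC(C)(C(=O)OCc1ccccc1)[C@H]1CCC(=O)[C@@H](CC[C@]2(C)O[C@@H]2CO[Si](C)(C)C(C)(C)C)[C@]1(C)CC(=O)O | intermediate
15 | keto dibenzyl ester: benzyl ester of 14, same configuration | CC(C)(C(=O)OCc1ccccc1)[C@H]1CCC(=O)[C@@H](CC[C@]2(C)O[C@@H]2CO[Si](C)(C)C(C)(C)C)[C@]1(C)CC(=O)OCc1ccccc1 | intermediate
16 | 15 with C8=CH2 in place of C8=O, same spatial arrangement at C5, C9, C10 | CC(C)(C(=O)OCc1ccccc1)[C@H]1CCC(=C)[C@@H](CC[C@]2(C)O[C@@H]2CO[Si](C)(C)C(C)(C)C)[C@]1(C)CC(=O)OCc1ccccc1 | intermediate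
17 | (8S) tertiary alcohol: C8 bears equatorial OH and axial CH3 (cis to the C10 methyl) | CC(C)(C(=O)OCc1ccccc1)[C@H]1CC[C@](C)(O)[C@@H](CC[C@]2(C)O[C@@H]2CO[Si](C)(C)C(C)(C)C)[C@]1(C)CC(=O)OCc1ccccc1 | intermediate
18 | trans-fused pyran, (13R,14R), C14–OH free, C15–OTBS | CC(C)(C(=O)OCc1ccccc1)[C@H]1CC[C@]2(C)O[C@@](C)([C@H](O)CO[Si](C)(C)C(C)(C)C)CC[C@H]2[C@]1(C)CC(=O)OCc1ccccc1 | intermediate
19 | pyran 14,15-diol, (13R,14R) | CC(C)(C(=O)OCc1ccccc1)[C@H]1CC[C@]2(C)O[C@@](C)([C@H](O)CO)CC[C@H]2[C@]1(C)CC(=O)OCc1ccccc1 | intermediate
20 | C15 p-toluenesulfonate of 19 | CC(C)(C(=O)OCc1ccccc1)[C@H]1CC[C@]2(C)O[C@@](C)([C@H](O)COS(=O)(=O)c3ccc(C)cc3)CC[C@H]2[C@]1(C)CC(=O)OCc1ccccc1 | intermediate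
21 | dibenzyl ester of 22 | CC(C)(C(=O)OCc1ccccc1)[C@H]1CC[C@]2(C)O[C@@](C)([C@H]3CO3)CC[C@H]2[C@]1(C)CC(=O)OCc1ccccc1 | intermediate
22 | 2-{(2R,4aS,5R,6S,8aS)-5-(carboxymethyl)-2,5,8a-trimethyl-2-[(2R)-oxiran-2-yl]octahydro-2H-chromen-6-yl}-2-methylpropanoic acid (CNP0160287.1) | CC(C)(C(=O)O)[C@H]1CC[C@]2(C)O[C@@](C)([C@H]3CO3)CC[C@H]2[C@]1(C)CC(=O)O | target

Total step count: 16. Longest linear sequence: 14 (steps 1–3 and 6–16).

Steps most likely to fail

1. Step 8.
   - What may go wrong: the C9 radical may be allylated before the acyl shift. The congested C10 radical may be trapped too slowly, so that the chain collapses or the radical disproportionates. The stannane may attack the wrong face.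
   - Fallback (polar, known reaction types, still a five-to-six ring enlargement): it sets out from 9 and 4 and comes back at 15.
   - Enolate 9 is alkylated with benzyl bromoacetate on the face opposite the C5 arm to give the keto diester F1, so that C10 is set before the ring change.
   - Aldehyde 4 is converted through its alkenyl nonaflate (NfF, phosphazene base) into the terminal alkyne F2 with the same carbon count.
   - The cerium acetylide of F2, a small nucleophile, adds to the hindered ketone of F1 to give the propargylic alcohol F3.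
   - Silver-catalysed carboxylative cyclisation (AgOAc, DBU, CO2) gives the alkylidene carbonate F4, and its hydrolysis gives the α-ketol F5.
   - Al(Ot-Bu)3-promoted α-ketol (acyloin) rearrangement, the reaction type of steroid D-homoannulation, moves the more substituted C10 from C8 to C9 with retention and gives the ring-enlarged hydroxy ketone F6.
   - SmI2 in THF/MeOH removes the α-hydroxyl group, and base equilibration of C9 leads to 15.

2. Step 5.
   - What may go wrong: the α-methyl group may change the binding mode of the enone, so that enantioface discrimination is poor. Turnover with the tetrasubstituted nucleophile may be slow.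
   - Fallback (racemic synthesis and resolution instead of asymmetric catalysis): it sets out from 6 and 7 and comes back at 8.
   - TiCl4-mediated Mukaiyama–Michael addition with aqueous work-up gives the racemic keto ester F7.
   - Preparative chromatography on a chiral phase gives the (S)-keto ester F8 beside the (R)-keto ester F9.
   - Thermodynamic silylation of F8 (TMSCl, NaI, Et3N, MeCN), which favours the more substituted enol silane, gives 8.

3. Step 13.
   - What may go wrong: O2 capture of the nearly planar C8 radical may show poor facial selectivity, since an intrinsic axial preference opposes the shielding by the C10 methyl group.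
   - Fallback (ionic anti addition instead of radical capture): it sets out from 16 and comes back at 17.
   - Oxymercuration (Hg(OAc)2, THF/H2O), in which water enters C8 from the unhindered equatorial side as in related 8(17)-labdenes, gives the organomercurial F10.
   - Demercuration with NaBH4/NaOH gives 17.

Further compounds
F1 | step 8 | keto diester, benzyl 2-[(1S)-2-(2-benzyloxy-2-oxoethyl)-2-methyl-3-oxocyclopentyl]-2-methylpropanoate (acetate arm trans to the C5 arm) | CC(C)(C(=O)OCc1ccccc1)[C@H]1CCC(=O)[C@]1(C)CC(=O)OCc1ccccc1
F2 | step 8 | terminal alkyne, tert-butyldimethyl{[(2R,3S)-3-methyl-3-(prop-2-yn-1-yl)oxiran-2-yl]methoxy}silane | C#CC[C@]1(C)O[C@@H]1CO[Si](C)(C)C(C)(C)C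
F3 | step 8 | propargylic alcohol from F1 and F2 (C8 carbinol configuration open) | CC(C)(C(=O)OCc1ccccc1)[C@H]1CCC(O)(C#CC[C@]2(C)O[C@@H]2CO[Si](C)(C)C(C)(C)C)[C@]1(C)CC(=O)OCc1ccccc1
F4 | step 8 | spiro alkylidene cyclic carbonate from F3 | CC(C)(C(=O)OCc1ccccc1)[C@H]1CCC2(OC(=O)OC2=CC[C@]3(C)O[C@@H]3CO[Si](C)(C)C(C)(C)C)[C@]1(C)CC(=O)OCc1ccccc1
F5 | step 8 | α-ketol, 1-acylcyclopentanol (C8–OH, C9=O) | CC(C)(C(=O)OCc1ccccc1)[C@H]1CCC(O)(C(=O)CC[C@]2(C)O[C@@H]2CO[Si](C)(C)C(C)(C)C)[C@]1(C)CC(=O)OCc1ccccc1
F6 | step 8 | ring-enlarged hydroxy ketone (C8=O, C9–OH) | CC(C)(C(=O)OCc1ccccc1)[C@H]1CCC(=O)C(O)(CC[C@]2(C)O[C@@H]2CO[Si](C)(C)C(C)(C)C)[C@]1(C)CC(=O)OCc1ccccc1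
F7 | step 5 | racemic keto ester, benzyl 2-methyl-2-(2-methyl-3-oxocyclopentyl)propanoate | CC1C(=O)CCC1C(C)(C)C(=O)OCc1ccccc1
F8 | step 5 | (S)-keto ester (C5 as in 8, C10 epimerisable) | CC(C)(C(=O)OCc1ccccc1)[C@H]1CCC(=O)C1C
F9 | step 5 | (R)-keto ester (unwanted enantiomer) | CC(C)(C(=O)OCc1ccccc1)[C@@H]1CCC(=O)C1C
F10 | step 13 | organomercurial, 17 with CH2HgOAc in place of the C8 methyl group | CC(C)(C(=O)OCc1ccccc1)[C@H]1CC[C@](C[Hg]OC(C)=O)(O)[C@@H](CC[C@]2(C)O[C@@H]2CO[Si](C)(C)C(C)(C)C)[C@]1(C)CC(=O)OCc1ccccc1
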